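If you want the bis adduct at one late hour across a row of charges, follow a single molecule of it and ask its chance of leaving, not just of forming.

| flask | substrate | gas | remark | time |
|---|---|---|---|---|
| north-west | 0.47 M | 100 mM (held) | run made earlier |  |
| north-east | 2.7 M | 100 mM (held) | run made earlier |  |
| summer | 0.40 M | 100 mM (held) |  | 3.0 min |
| dusk | 0.60 M | 100 mM (held) |  | 3.0 min |
| spring | 1.0 M | 100 mM (held) |  | 3.0 min |
| noon | 1.5 M | 100 mM (held) |  | 3.0 min |
| midnight | 2.5 M | 100 mM (held) |  | 3.0 min |

- north-west (time / s: bis adduct / %, substrate / %): 10.0: 0.7, 57.9; 20.0: 3.2, 27.9; 40.0: 8.1, 4.1; 60.0: 13.9, 1.0; 120: 24.8, 0.3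
- north-east (time / s: bis adduct / %, substrate / %): 10.0: 0, 84.8; 20.0: 0.7, 69.0; 40.0: 0.9, 41.9; 60.0: 3.3, 20.1; 120: 16.3, 0.4

(each reading ± 0.5 percentage points)

- at the start none of partner is dissolved
- the analysis behind the earlier runs scatters by 0.5 percentage points, standard deviation
- steps that have been proposed: substrate + partner -> single product + by-product; partner + single product -> bis adduct + by-product; partner + bis adduct -> triple product + by-product; partner + triple product -> tetra adduct + by-product; partner -> decomposed reagent; gas <-> partner; bis adduct <-> isomer of the product
- "hardly changes" means that all values lie within two and a half points (for a concentration: within two and a half percent of the largest)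

- amount of bis adduct at the end, in percent of the substrate charged for summer, dusk, spring, noon, midnight, in this order
- the shape of the row from first to last (falls all the way / rises, then falls / falls, then rises / rises all the way / hardly changes)

**Bench rule.** Extend the last slope. Between 60.0 s and 120 s the north-west bis adduct gained 0.109 min⁻¹, as a fraction of the charge. Carried on to 3.0 min, that line reaches 35.7 % in that flask.

**Its border.** But the north-west slope before it was steeper, 0.174 min⁻¹. Let the slope fall in line with the bis adduct present. The loss of slope per unit of bis adduct gained is then the leak, 0.778 min⁻¹, a rough reading given a scatter of 0.5 percentage points. I treat it as a lumped pseudo-first-order constant, assuming steady dissolved partner, though the fall in the north-west slope may have other causes too. On this reading the slope reaches zero at a ceiling of 33.4 %. Over the 60.0 s from the last north-west reading to 3.0 min, leak times time is 0.778, which is not small against one, so the straight line stops serving here.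

**My reckoning.** The distance to the ceiling shrinks to 0.459 of itself, about half. Taking the north-west leak and ceiling for both flasks, I reckon from their last readings 29.4 % for the north-west flask and 25.5 % for the north-east flask. These two charges lie near the ends of the row, so I expect the row to fall by about 3.9 points.

**The forecast.** It gave 33 %, 32 %, 30 %, 28.5 % and 26.5 %, shape falls all the way, its summer value standing above my north-west figure. It expected growth that “slows slightly, perhaps through loss to the triple product”.

**The flask.** The row came out 27.3 %, 27.4 %, 27.3 %, 26.8 %, 25.0 %: hardly changes.

    substrate + partner → single product + by-product (k = 1.10 M⁻¹ s⁻¹)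
    partner + single product → bis adduct + by-product (k = 0.0630 M⁻¹ s⁻¹)
    partner + bis adduct → triple product + by-product (k = 0.0940 M⁻¹ s⁻¹)
    partner + triple product → tetra adduct + by-product (k = 0.0880 M⁻¹ s⁻¹)
    partner → decomposed reagent (k = 0.0160 s⁻¹)
    gas ⇌ partner, rate k6*(csat - [partner]) (kL = 0.520 s⁻¹)
    bis adduct ⇌ isomer of the product (K = 0.190, k = 0.0370 s⁻¹)

**What ran.** The leak, started from summer's halfway 21.7 %, gives 29.7 %, above summer's 27.3 %. Started from dusk's halfway 20.8 %, it gives 29.5 %, where dusk held 27.4 %. In summer, half the turnover of substrate with partner up to the asked time was done by 0.195 min, and at 1.50 min substrate stood at 0.0265 %, with single product at 66.2 %. From then to 3.00 min, summer's single product fell to 39.2 % while its triple product rose to 17.6 %.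

The earlier runs and the new flask were computed with constants of no real substance; noise was put on by code.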